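**Retrosynthetic overview**

1. The target is taken back to its dodeca-O-benzyl ether; global hydrogenolysis is the last step.
2. Ring C of the lower unit (O1–C2–C3–C4–C4a–C8a) is opened across C4–C3 and O1–C2 by a retro-oxa-[4+2] into an ortho-quinone methide on ring A and a (Z)-enol gallate. The enabling feature is that C4 is an unsubstituted benzylic CH2 ortho to the ring oxygen O1 on the phloroglucinol ring A (heterodiene C4=C4a–C8a=O1), and that the cis C2-aryl/C3-O-galloyl pair maps onto a (Z)-2-arylvinyl gallate.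
3. The ortho-quinone methide comes from a salicyl alcohol, made by ortho-formylation and reduction of a phenol whose only free hydroxyl is flanked by the upper unit (this fixes the 4→8 constitution). That phenol comes from a Friedel–Crafts union of a (2S)-4-methoxyflavan with 3,5-bis(benzyloxy)phenol (interflavan bond, 2,4-trans).
4. The upper unit comes from (−)-epicatechin: C2 from the chiral pool, C4 oxidised while the C3 hydroxyl is still present, C3 then deoxygenated. The enol gallate comes from a Z-selective ruthenium-catalysed addition of tri-O-benzylgallic acid to an arylacetylene.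
5. Ring order: the upper unit's rings are bought; ring A of the lower unit is attached at C4 of the upper unit; ring C of the lower unit is closed in the penultimate step, with ring B and the gallate carried in.

Key step: step 10

Remark: the sense of induction of the chiral phosphoric acid on this chiral substrate cannot be predicted with confidence; the catalyst is defined as the antipode matched to the (2R,3R) ring, to be chosen by one pilot run with each antipode.

**Route**

Step 1
Reactants: 1 (−)-epicatechin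
Product: 2 5,7,3',4'-tetra-O-benzyl-(−)-epicatechin
Conditions: BnBr (4.4 equiv), K2CO3, DMF, 0 °C to rt, argon
Reagents that add atoms: benzyl bromide, BrCc1ccccc1
Why: Williamson etherification in which carbonate deprotonates only the four phenols, so the secondary C3 hydroxyl stays free and no stereocentre is touched.

Step 2
Reactants: 2 5,7,3',4'-tetra-O-benzyl-(−)-epicatechin
Product: 3 (2R,3R,4S)-5,7-bis(benzyloxy)-2-[3,4-bis(benzyloxy)phenyl]-4-methoxychroman-3-ol
Conditions: 2,3-dichloro-5,6-dicyano-1,4-benzoquinone (DDQ, 2 equiv), MeOH (excess), CH2Cl2, rt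
Reagents that add atoms: methanol, CO
Why: DDQ benzylic oxidation (hydride abstraction at C4 to a cation stabilised by the 5,7-dioxygenated ring A and O1), a standard C4 functionalisation of benzylated flavan-3-ols, with methanol adding anti to the C3 hydroxyl and the C2 aryl group to set the 3,4-trans C4 centre.

Step 3
Reactants: 3 (2R,3R,4S)-5,7-bis(benzyloxy)-2-[3,4-bis(benzyloxy)phenyl]-4-methoxychroman-3-ol
Product: 4 O-[(2R,3R,4S)-5,7-bis(benzyloxy)-2-[3,4-bis(benzyloxy)phenyl]-4-methoxychroman-3-yl] S-methyl dithiocarbonate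
Conditions: NaH, CS2, THF, 0 °C; then MeI, rt
Reagents that add atoms: carbon disulfide, S=C=S; iodomethane, CI
Why: xanthate formation (first half of the Barton–McCombie deoxygenation) at the only free hydroxyl, with all configurations retained.

Step 4
Reactants: 4 O-[(2R,3R,4S)-5,7-bis(benzyloxy)-2-[3,4-bis(benzyloxy)phenyl]-4-methoxychroman-3-yl] S-methyl dithiocarbonate
Product: 5 (2S,4R)-5,7-bis(benzyloxy)-2-[3,4-bis(benzyloxy)phenyl]-4-methoxychroman (2,4-trans)
Conditions: Bu3SnH (3 equiv, kept concentrated), azobisisobutyronitrile (cat.), toluene, 100 °C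
Reagents that add atoms: none
Why: Barton–McCombie radical deoxygenation in which the secondary C3 radical is reduced by the stannane faster than it can open the C2–O1 bond; C2 and C4 are untouched and the C2 descriptor changes from R to S only through the change in priorities.

Step 5
Reactants: 5 (2S,4R)-5,7-bis(benzyloxy)-2-[3,4-bis(benzyloxy)phenyl]-4-methoxychroman; 6 3,5-bis(benzyloxy)phenol (4 equiv)
Product: 7 3,5-bis(benzyloxy)-2-[(2S)-2,4-trans-5,7-bis(benzyloxy)-2-[3,4-bis(benzyloxy)phenyl]chroman-4-yl]phenol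
Conditions: Me3SiOTf (0.2 equiv), CH2Cl2, −78 to −30 °C
Reagents that add atoms: none
Why: Friedel–Crafts arylation of the ionised C4 ether, the reaction type by which interflavan bonds are made from 4-alkoxyflavans; the phenol should react ortho to its free hydroxyl (less hindered than the position between the two benzyloxy groups, as in cinnamylation of the same phenol), and the aryl group should enter anti to the C2 aryl group, pseudo-axial and away from the peri 5-benzyloxy group, which sets the 2,4-trans centre.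

Step 6
Reactants: 7 3,5-bis(benzyloxy)-2-[(2S)-2,4-trans-5,7-bis(benzyloxy)-2-[3,4-bis(benzyloxy)phenyl]chroman-4-yl]phenol
Product: 8 4,6-bis(benzyloxy)-2-hydroxy-3-[(2S)-2,4-trans-5,7-bis(benzyloxy)-2-[3,4-bis(benzyloxy)phenyl]chroman-4-yl]benzaldehyde
Conditions: MgCl2, Et3N, (CH2O)n, THF, reflux; 1 M HCl work-up
Reagents that add atoms: paraformaldehyde (formaldehyde), C=O
Why: magnesium-mediated ortho-formylation of a phenol (Casnati–Skattebøl reaction), which is specific for the position ortho to the hydroxyl; only one such position is free, so the carbon that becomes C4 of the lower unit is placed unambiguously.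

Step 7
Reactants: 8 4,6-bis(benzyloxy)-2-hydroxy-3-[(2S)-2,4-trans-5,7-bis(benzyloxy)-2-[3,4-bis(benzyloxy)phenyl]chroman-4-yl]benzaldehyde
Product: 9 3,5-bis(benzyloxy)-2-(hydroxymethyl)-6-[(2S)-2,4-trans-5,7-bis(benzyloxy)-2-[3,4-bis(benzyloxy)phenyl]chroman-4-yl]phenol
Conditions: NaBH4 (1.2 equiv), THF/MeOH, −20 °C; sat. NH4Cl; used at once
Reagents that add atoms: none
Why: borohydride reduction of the aldehyde, with low temperature and a neutral quench meant to keep the electron-rich salicyl alcohol from losing water prematurely.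

Step 8
Reactants: 10 3,4,5-tris(benzyloxy)benzaldehyde
Product: 11 1,2,3-tris(benzyloxy)-5-ethynylbenzene
Conditions: dimethyl (1-diazo-2-oxopropyl)phosphonate, K2CO3, MeOH/THF, rt
Reagents that add atoms: dimethyl (1-diazo-2-oxopropyl)phosphonate, CC(=O)C(=[N+]=[N-])P(=O)(OC)OC
Why: Seyferth–Gilbert homologation in the Ohira–Bestmann variant, which converts non-enolisable aromatic aldehydes into terminal alkynes under mild carbonate conditions that benzyl ethers tolerate.

Step 9
Reactants: 11 1,2,3-tris(benzyloxy)-5-ethynylbenzene; 12 3,4,5-tris(benzyloxy)benzoic acid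
Product: 13 (Z)-2-[3,4,5-tris(benzyloxy)phenyl]ethenyl 3,4,5-tris(benzyloxy)benzoate
Conditions: Ru(2-methylallyl)2(Ph2P(CH2)4PPh2) (3 mol %), toluene, 65 °C
Reagents that add atoms: none
Why: ruthenium-catalysed anti-Markovnikov addition of a carboxylic acid to a terminal arylacetylene through a ruthenium vinylidene, a reaction type that gives (Z)-enol esters, so the alkene geometry is set by the catalyst.

Step 10
Reactants: 9 3,5-bis(benzyloxy)-2-(hydroxymethyl)-6-[(2S)-2,4-trans-5,7-bis(benzyloxy)-2-[3,4-bis(benzyloxy)phenyl]chroman-4-yl]phenol; 13 (Z)-2-[3,4,5-tris(benzyloxy)phenyl]ethenyl 3,4,5-tris(benzyloxy)benzoate (3 equiv)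
Product: 15 dodeca-O-benzyl ether of the target, via ortho-quinone methide 14 (not isolated)
Conditions: 3,3'-bis(2,4,6-triisopropylphenyl)-1,1'-binaphthyl-2,2'-diyl hydrogen phosphate (10 mol %, antipode giving 15), 5 Å molecular sieves, PhCF3, −20 °C to rt, slow addition of 9
Reagents that add atoms: none
Why: Proposed new method: the phosphoric acid dehydrates the salicyl alcohol 9 (the water lost is taken up by the sieves) to the hydrogen-bonded ortho-quinone methide 14 (heterodiene C4=C4a–C8a=O1), which should undergo an inverse-electron-demand oxa-[4+2] cycloaddition (hetero-Diels–Alder) with the electron-rich (Z)-enol ester 13, forming C4–C3 and O1–C2 in one asynchronous concerted event; the closest known reaction types are the chiral-phosphoric-acid-catalysed [4+2] cycloadditions of in situ generated ortho-quinone methides with styrenes, vinyl sulfides and enol ethers, and the thermal cycloaddition of ortho-quinone methides with beta-substituted styrenes to give 2-aryl-3-substituted chromans. Ring C of the lower unit is closed as a six-membered dihydropyran by this intermolecular [4+2] annulation, which rearomatises ring A. Regiochemistry (aryl at C2, acyloxy at C3) follows from the polarisation of 13: the methide carbon bonds to the oxygen-bearing alkene carbon so that positive charge builds up at the benzylic carbon, where it is stabilised by the tris(benzyloxy)phenyl ring far better than an acyloxy group could stabilise it at the other carbon, and the phenolic oxygen then bonds there. The 2,3-cis relationship is set by suprafacial addition across the (Z)-alkene, and the absolute (2R,3R) configuration by the chiral phosphate bound at O1, which selects the alkene enantioface that bonds (one heterodiene face combined with one orientation of the aryl and acyloxy groups), the resident 2,4-trans flavanyl group at C8 reinforcing it in the matched pairing. The 4→8 constitution is secured because only the hydroxyl flanked by the flavanyl group is free, and Friedel–Crafts self-alkylation of the electron-rich rings by 14 is held back by slow addition of 9 to excess 13.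

Step 11
Reactants: 15 dodeca-O-benzyl ether of the target
Product: 16 the target, (2S)-2,4-trans-luteoliflavan-(4→8)-(−)-epigallocatechin 3-O-gallate
Conditions: H2 (1 atm), Pd(OH)2/C, THF/MeOH 1:1, rt
Reagents that add atoms: none
Why: hydrogenolysis of the twelve benzyl ethers under neutral conditions, which should leave the gallate ester, the interflavan bond and all four stereocentres untouched.

**Compound list**

1 | (−)-epicatechin, (2R,3R)-2-(3,4-dihydroxyphenyl)chromane-3,5,7-triol | O[C@@H]1Cc2c(O)cc(O)cc2O[C@@H]1c1ccc(O)c(O)c1 | starting material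
2 | 5,7,3',4'-tetra-O-benzyl-(−)-epicatechin, (2R,3R)-5,7-bis(benzyloxy)-2-[3,4-bis(benzyloxy)phenyl]chroman-3-ol | O[C@@H]1Cc2c(OCc3ccccc3)cc(OCc3ccccc3)cc2O[C@@H]1c1ccc(OCc2ccccc2)c(OCc2ccccc2)c1 | intermediate
3 | (2R,3R,4S)-5,7-bis(benzyloxy)-2-[3,4-bis(benzyloxy)phenyl]-4-methoxychroman-3-ol (methoxy trans to the 3-hydroxyl and to the 2-aryl group) | CO[C@@H]1[C@@H](O)[C@@H](c2ccc(OCc3ccccc3)c(OCc3ccccc3)c2)Oc2cc(OCc3ccccc3)cc(OCc3ccccc3)c21 | intermediate
4 | O-[(2R,3R,4S)-5,7-bis(benzyloxy)-2-[3,4-bis(benzyloxy)phenyl]-4-methoxychroman-3-yl] S-methyl dithiocarbonate | CO[C@@H]1[C@@H](OC(=S)SC)[C@@H](c2ccc(OCc3ccccc3)c(OCc3ccccc3)c2)Oc2cc(OCc3ccccc3)cc(OCc3ccccc3)c21 | intermediate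
5 | (2S,4R)-5,7-bis(benzyloxy)-2-[3,4-bis(benzyloxy)phenyl]-4-methoxychroman (2,4-trans) | CO[C@@H]1C[C@@H](c2ccc(OCc3ccccc3)c(OCc3ccccc3)c2)Oc2cc(OCc3ccccc3)cc(OCc3ccccc3)c21 | intermediate
6 | 3,5-bis(benzyloxy)phenol | Oc1cc(OCc2ccccc2)cc(OCc2ccccc2)c1 | starting material
7 | 3,5-bis(benzyloxy)-2-[(2S)-2,4-trans-5,7-bis(benzyloxy)-2-[3,4-bis(benzyloxy)phenyl]chroman-4-yl]phenol | Oc1cc(OCc2ccccc2)cc(OCc2ccccc2)c1[C@@H]1C[C@@H](c2ccc(OCc3ccccc3)c(OCc3ccccc3)c2)Oc2cc(OCc3ccccc3)cc(OCc3ccccc3)c21 | intermediate
8 | 4,6-bis(benzyloxy)-2-hydroxy-3-[(2S)-2,4-trans-5,7-bis(benzyloxy)-2-[3,4-bis(benzyloxy)phenyl]chroman-4-yl]benzaldehyde | O=Cc1c(OCc2ccccc2)cc(OCc2ccccc2)c([C@@H]2C[C@@H](c3ccc(OCc4ccccc4)c(OCc4ccccc4)c3)Oc3cc(OCc4ccccc4)cc(OCc4ccccc4)c32)c1O | intermediate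
9 | 3,5-bis(benzyloxy)-2-(hydroxymethyl)-6-[(2S)-2,4-trans-5,7-bis(benzyloxy)-2-[3,4-bis(benzyloxy)phenyl]chroman-4-yl]phenol | OCc1c(OCc2ccccc2)cc(OCc2ccccc2)c([C@@H]2C[C@@H](c3ccc(OCc4ccccc4)c(OCc4ccccc4)c3)Oc3cc(OCc4ccccc4)cc(OCc4ccccc4)c32)c1O | intermediate
10 | 3,4,5-tris(benzyloxy)benzaldehyde | O=Cc1cc(OCc2ccccc2)c(OCc2ccccc2)c(OCc2ccccc2)c1 | starting material
11 | 1,2,3-tris(benzyloxy)-5-ethynylbenzene | C#Cc1cc(OCc2ccccc2)c(OCc2ccccc2)c(OCc2ccccc2)c1 | intermediate
12 | 3,4,5-tris(benzyloxy)benzoic acid | OC(=O)c1cc(OCc2ccccc2)c(OCc2ccccc2)c(OCc2ccccc2)c1 | starting material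
13 | (Z)-2-[3,4,5-tris(benzyloxy)phenyl]ethenyl 3,4,5-tris(benzyloxy)benzoate | O=C(O/C=C\c1cc(OCc2ccccc2)c(OCc2ccccc2)c(OCc2ccccc2)c1)c1cc(OCc2ccccc2)c(OCc2ccccc2)c(OCc2ccccc2)c1 | intermediate
14 | ortho-quinone methide, 3,5-bis(benzyloxy)-6-methylidene-2-[(2S)-2,4-trans-5,7-bis(benzyloxy)-2-[3,4-bis(benzyloxy)phenyl]chroman-4-yl]cyclohexa-2,4-dien-1-one | C=C1C(OCc2ccccc2)=CC(OCc2ccccc2)=C([C@@H]2C[C@@H](c3ccc(OCc4ccccc4)c(OCc4ccccc4)c3)Oc3cc(OCc4ccccc4)cc(OCc4ccccc4)c32)C1=O | intermediate
15 | dodeca-O-benzyl ether of the target (lower unit (2R,3R), 2,3-cis; upper unit (2S), 2,4-trans) | O=C(O[C@@H]1Cc2c(OCc5ccccc5)cc(OCc5ccccc5)c([C@@H]3C[C@@H](c4ccc(OCc5ccccc5)c(OCc5ccccc5)c4)Oc4cc(OCc5ccccc5)cc(OCc5ccccc5)c43)c2O[C@@H]1c1cc(OCc5ccccc5)c(OCc5ccccc5)c(OCc5ccccc5)c1)c1cc(OCc5ccccc5)c(OCc5ccccc5)c(OCc5ccccc5)c1 | intermediate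
16 | the target, (2S)-2,4-trans-luteoliflavan-(4→8)-(−)-epigallocatechin 3-O-gallate (lower unit (2R,3R); upper unit (2S,4R)) | O=C(O[C@@H]1Cc2c(O)cc(O)c([C@@H]3C[C@@H](c4ccc(O)c(O)c4)Oc4cc(O)cc(O)c43)c2O[C@@H]1c1cc(O)c(O)c(O)c1)c1cc(O)c(O)c(O)c1 | target

**Step count and risks**

Total step count: 11. Longest linear sequence: 9 steps (steps 1 to 7, 10 and 11).

Most likely to fail, step 10: the ortho-quinone methide may be consumed by Friedel–Crafts self-alkylation of the electron-rich rings, the catalyst may discriminate poorly between the alkene faces on this chiral heterodiene, or ionisation at C2 may erode the cis relationship. The fallback takes the lower flavan-3-ol ring from the chiral pool instead of building it. It sets out from 5, which is condensed (Me3SiOTf, CH2Cl2, −78 °C) with an excess of octa-O-benzyl-(−)-epigallocatechin gallate F1, itself obtained from commercial (−)-epigallocatechin gallate with BnBr and K2CO3 in DMF. The cation from 5 should arylate C8 of F1, the position at which benzylated flavan-3-ols react, anti to the C2 aryl group. The fallback comes back to the route at 15.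

Second, step 5: regiocontrol may be lost through alkylation para to the free hydroxyl or double alkylation of the nucleophile. The fallback uses a symmetrical nucleophile and differentiates the oxygens afterwards. It sets out from 5, which is condensed with excess phloroglucinol (Me3SiOTf, THF/CH2Cl2, −40 °C) to give 2-[(2S)-2,4-trans-5,7-bis(benzyloxy)-2-[3,4-bis(benzyloxy)phenyl]chroman-4-yl]benzene-1,3,5-triol F2, in which both free ring positions are equivalent. Vilsmeier–Haack formylation (POCl3, DMF, EtOAc, 0 °C, then aqueous hydrolysis) should give 2,4,6-trihydroxy-3-[(2S)-2,4-trans-5,7-bis(benzyloxy)-2-[3,4-bis(benzyloxy)phenyl]chroman-4-yl]benzaldehyde F3. Dibenzylation (BnBr 2.1 equiv, K2CO3, DMF, 0 °C) should then take the para hydroxyl and the less hindered ortho hydroxyl and spare the chelated hydroxyl flanked by the flavanyl group. The fallback comes back to the route at 8.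

Third, step 7: the aldehyde may be over-reduced to a methyl group through in-flask elimination to the quinone methide and hydride capture, or the salicyl alcohol may self-condense on isolation. The fallback avoids any carbonyl reduction. It sets out from 7, which is ortho-hydroxymethylated with PhB(OH)2 and (CH2O)n (cat. EtCO2H, toluene, reflux with water removal) to give the storable cyclic boronate 5,7-bis(benzyloxy)-2-phenyl-8-[(2S)-2,4-trans-5,7-bis(benzyloxy)-2-[3,4-bis(benzyloxy)phenyl]chroman-4-yl]-4H-1,3,2-benzodioxaborin F4. Transesterification with propane-1,3-diol (THF, rt) just before the key step releases the salicyl alcohol, and the fallback comes back to the route at 9.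

**Further compounds**

F1 | step 10 | octa-O-benzyl-(−)-epigallocatechin gallate | O=C(O[C@@H]1Cc2c(OCc3ccccc3)cc(OCc3ccccc3)cc2O[C@@H]1c1cc(OCc2ccccc2)c(OCc2ccccc2)c(OCc2ccccc2)c1)c1cc(OCc2ccccc2)c(OCc2ccccc2)c(OCc2ccccc2)c1
F2 | step 5 | 2-[(2S)-2,4-trans-5,7-bis(benzyloxy)-2-[3,4-bis(benzyloxy)phenyl]chroman-4-yl]benzene-1,3,5-triol | Oc1cc(O)c([C@@H]2C[C@@H](c3ccc(OCc4ccccc4)c(OCc4ccccc4)c3)Oc3cc(OCc4ccccc4)cc(OCc4ccccc4)c32)c(O)c1
F3 | step 5 | 2,4,6-trihydroxy-3-[(2S)-2,4-trans-5,7-bis(benzyloxy)-2-[3,4-bis(benzyloxy)phenyl]chroman-4-yl]benzaldehyde | O=Cc1c(O)cc(O)c([C@@H]2C[C@@H](c3ccc(OCc4ccccc4)c(OCc4ccccc4)c3)Oc3cc(OCc4ccccc4)cc(OCc4ccccc4)c32)c1O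
F4 | step 7 | 5,7-bis(benzyloxy)-2-phenyl-8-[(2S)-2,4-trans-5,7-bis(benzyloxy)-2-[3,4-bis(benzyloxy)phenyl]chroman-4-yl]-4H-1,3,2-benzodioxaborin | B1(c2ccccc2)OCc2c(OCc3ccccc3)cc(OCc3ccccc3)c([C@@H]3C[C@@H](c4ccc(OCc5ccccc5)c(OCc5ccccc5)c4)Oc4cc(OCc5ccccc5)cc(OCc5ccccc5)c43)c2O1
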